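## Analysis of the target

Target 13 is (4,5-dichloro-1H-pyrrol-2-yl)[2,4-dihydroxy-3-(4-methylpentyl)phenyl]methanone. A benzene ring (C1'–C6') and a pyrrole ring (N1, C2–C5) are joined through one ketone carbon, which sits on C1' and on pyrrole C2. The benzene ring is substituted on four neighbouring carbons: the ketone on C1', hydroxyl on C2', the 4-methylpentyl chain on C3', hydroxyl on C4', with hydrogen on C5' and C6'. The pyrrole carries chlorine on C4 and C5 and a free N–H. There is no stereocentre, so the problem is purely one of constitution and of the order of events.

The sensitive groups are the two C–Cl bonds (lost under hydrogenolysis or with low-valent metals), the acidic N–H, and the electron-rich resorcinol. In the resorcinol, C5' is activated by both hydroxyl groups and the benzylic CH2 of the chain lies between them. The difficulty is that an electrophilic chlorination of the pyrrole cannot be run once the oxygenated arene is present, and that four contiguous arene substituents must be placed without regiochemical doubt.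

The strategy rests on the oxygens at C2' and C4' standing 1,3 to each other, with the alkylated C3' between them and the acyl group on C1'. That is the pattern of a 4-acyl-2-alkylcyclohexane-1,3-dione that lacks only the unsaturation between C5' and C6'. The benzene ring can therefore be built as a saturated carbocycle by carbonyl condensations on a finished dichloropyrrole and aromatized at the end.

## Retrosynthetic reasoning

**13 to 12.** No skeletal bond is cut. Two hydrogens are added back at C5' and C6', which turns the arene into the cyclohexane-1,3-dione 12. This converts a problem of arene substitution into carbonyl chemistry: the oxygens at C2' and C4' become ketones, and C1' and C3' become doubly activated carbons. The forward reaction must dehydrogenate without touching the C–Cl bonds, which excludes metal-catalysed hydrogen transfer, and without oxidizing the resorcinol it creates.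

**12 to 5 and 10, through 11.** The C2'–C3' bond is cut first as a Claisen condensation, which reveals the δ-keto ester 11. The C1'–C6' bond is then cut as a conjugate addition. These are the natural places. C2' is at the carboxyl oxidation level and can be an ester. C3' is α to the C4' ketone and C6' is β to it. So C1' and C2' come from the β-keto ester 5, and C3'–C6' come from the vinyl ketone 10. The gain is convergence: the pyrrole arrives on one partner with both chlorines, the chain arrives on the other, and one operation makes two C–C bonds and the ring. The forward reaction has to alkylate 5 once at carbon and then close the ring on the ester carbonyl, not on the pyrrolyl ketone.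

**5 to 1 and 2, through 3 and 4.** The bond between the ketone carbon and its α-methylene is cut. Acid 1 already holds both chlorines, so no chlorination appears anywhere in the route. The forward reaction is acylation of the malonate half-ester 2 by the activated acid 3, followed by decarboxylation of 4.

**10 to 9, then to 6 and 7, through 8.** The ketone is taken back to the allylic alcohol 9. The bond between the carbinol carbon and the first chain methylene is then cut, giving the Grignard reagent 8 (from bromide 6) and the aldehyde 7. The carbon of 8 that carries magnesium ends up as C3' of the arene. The forward reactions are a 1,2-addition and an oxidation that does not destroy the vinyl ketone.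

## Alternatives that were turned down

**Alternative 1:** The pyrrole ring is cut at N1–C5 and C2–C3.
- **Disconnection.** N1, C2 and the ketone would come from the aminomethyl aryl ketone A2, 2-amino-1-[2,4-dimethoxy-3-(4-methylpentyl)phenyl]ethan-1-one, handled as its hydrochloride. C3–C5 with the C4 chlorine would come from the 2-chlorovinamidinium salt A3.
- **Forward key step.** Under alkoxide the amine of A2 exchanges with one dimethylamino group of A3. The carbanion between nitrogen and the ketone then attacks the remaining iminium carbon, and loss of the second dimethylamino group gives the pyrrole A1, (4-chloro-1H-pyrrol-2-yl)[2,4-dimethoxy-3-(4-methylpentyl)phenyl]methanone.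
- **For.** This condensation type is dependable for 2-acylpyrroles and fixes the C4 chlorine without a regiochemical question. Its ring closure has no competing mode like the aldol closure the chosen key step must avoid, so on that point it is the stronger plan.
- **Against.** A1 holds only one chlorine. C5 would have to be chlorinated electrophilically in the presence of the dimethoxyarene, whose C5' is ortho and para to the two methoxy groups and at least as nucleophilic as C5 of an acylpyrrole. Two aryl methyl ethers must then be cleaved. A2 takes several steps from the arene and, as a free α-amino ketone, tends to self-condense.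
- **Comparison.** About seven to eight steps against five. The chosen strategy offers both chlorines from the first flask, no protecting group, and no electrophile ever meeting the electron-rich ring.

**Alternative 2:** The benzene ring is cut at C1'–C2' and C5'–C6'.
- **Disconnection.** C1' and C6' would come from the ethynyl ketone A5, tert-butyl 2,3-dichloro-5-(prop-2-ynoyl)-1H-pyrrole-1-carboxylate. C2'–C5' would come from the diene A6, 1-methoxy-2-(4-methylpentyl)-1,3-bis(trimethylsilyloxy)buta-1,3-diene.
- **Forward key step.** A [4+2] cycloaddition joins the nucleophilic CH2 terminus of A6 to the alkyne terminus of A5. The cyclohexadiene adduct loses its methoxy and silyl groups to give A4, tert-butyl 2,3-dichloro-5-[2,4-dihydroxy-3-(4-methylpentyl)benzoyl]-1H-pyrrole-1-carboxylate.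
- **For.** The arene arrives at the correct oxidation level, so no oxidant touches the finished resorcinol; this is stronger than the chosen route. The chlorines are also present from the start, which is equal.
- **Against.** A6 is hindered in its s-cis conformation by the substituent on its central carbon, is moisture-sensitive, and needs an alkylation and two silylations. With an ynone the reaction may run stepwise (Mukaiyama–Michael). The ketene acetal carbon could then close on the ketone carbonyl and not on the α-carbon, which would place the pyrrole directly on the benzene ring. A5 needs N-protection, since a free pyrrolyl ynone would add its own N–H, then conversion of the acid into the ynone, and removal of the carbamate at the end.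
- **Comparison.** About eight steps. The chosen strategy offers three robust precursors, a ring closure under equilibrium control and not a kinetically controlled cycloaddition, and no protecting group.

**Alternative 3:** The pyrrole ring and the ketone are both traced back to a pyridine N-oxide.
- **Disconnection.** The precursor would be A8, 2,3-dichloro-6-[2,4-dimethoxy-3-(4-methylpentyl)phenyl]pyridine 1-oxide, a biaryl available by cross-coupling and N-oxidation.
- **Forward key step.** Irradiation moves oxygen from nitrogen to the aryl-bearing C6 through valence isomers. C6 is pushed out of the ring as the ketone carbon and nitrogen bonds to the former C5, giving A7, (4,5-dichloro-1H-pyrrol-2-yl)[2,4-dimethoxy-3-(4-methylpentyl)phenyl]methanone.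
- **For.** One step creates the pyrrole and the ketone together. Both chlorines come from the pyridine, never from electrophilic chlorination, which equals the chosen route. The plan is in principle more convergent.
- **Against.** The substrate gives no control between the two α-carbons: oxygen can migrate to the chlorine-bearing C2 as well as to C6. Deoxygenation and other rearrangement paths of the excited N-oxide also compete. N-oxidation is slow because the nitrogen is flanked by chlorine and an aryl group and is electron-poor. The methyl ethers must be cleaved afterwards, and the key step is dilute photochemistry.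
- **Comparison.** About six to seven steps. The chosen strategy offers a key step whose outcome is fixed by an enolate sink and not by excited-state partitioning, and it needs no ether cleavage.

Key step: step 4

## Route

Assumption: the target has no stereocentre; alcohol 9 is used as the racemate and the substituted sp3 ring carbons of 11 and 12 are freely enolizable, so no configuration has to be controlled.

Step 1
Reactants: 1 4,5-dichloro-1H-pyrrole-2-carboxylic acid; 2 potassium methyl malonate
Product: 5 methyl 3-(4,5-dichloro-1H-pyrrol-2-yl)-3-oxopropanoate, via acyl imidazolide 3 (not isolated), via acylmalonate half-ester 4 (not isolated)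
Conditions: CDI, THF, rt; then 2, MgCl2, Et3N, MeCN, rt → 45 °C; 1 M HCl
Reagents that add atoms: 1,1'-carbonyldiimidazole (CDI), O=C(n1ccnc1)n1ccnc1 (supplies the imidazol-1-yl group of 3 only; none of its atoms remain in 5)
Why: Decarboxylative Claisen condensation of a magnesium malonate half-ester (Masamune-type): imidazolide 3 acylates the magnesium enolate of 2 at carbon to give 4, which loses CO2 on acidic work-up. The nearly neutral conditions tolerate the free N–H, and the chlorine on C5 shields the nitrogen from self-acylation.

Step 2
Reactants: 6 1-bromo-5-methylhexane; 7 acrolein
Product: 9 racemic 8-methylnon-1-en-3-ol, via 5-methylhexylmagnesium bromide 8 (not isolated)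
Conditions: Mg, I2 (cat.), THF, reflux; then 7, THF, −78 → 0 °C; aq. NH4Cl
Reagents that add atoms: magnesium, [Mg] (held in 8 only; none remains in 9)
Why: Grignard formation from a primary bromide, then 1,2-addition of the hard organomagnesium nucleophile to the aldehyde carbonyl of acrolein at low temperature. The carbinol centre forms as a racemate and is removed in step 3.

Step 3
Reactants: 9 racemic 8-methylnon-1-en-3-ol
Product: 10 8-methylnon-1-en-3-one
Conditions: activated MnO2 (excess), CH2Cl2, rt; filtration through Celite; cold concentration, used at once
Reagents that add atoms: none
Why: Oxidation of an allylic alcohol on activated MnO2, selective for the allylic carbinol. Work-up is filtration only, which suits a volatile vinyl ketone that polymerizes easily.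

Step 4
Reactants: 5 methyl 3-(4,5-dichloro-1H-pyrrol-2-yl)-3-oxopropanoate; 10 8-methylnon-1-en-3-one
Product: 12 4-(4,5-dichloro-1H-pyrrole-2-carbonyl)-2-(4-methylpentyl)cyclohexane-1,3-dione, via Michael adduct 11 (not isolated)
Conditions: NaOMe (0.2 equiv), MeOH, 0 °C → rt, slow addition of 10; then NaOMe (3 equiv), MeOH, reflux; 1 M HCl
Reagents that add atoms: none
Why: Catalytic methoxide forms the stabilized enolate of 5, which adds through carbon to the terminal alkene carbon of 10 (Michael addition, C1'–C6') to give 11. With excess methoxide at reflux, 11 equilibrates among its enolates, and the one at the chain-bearing methylene (C3') attacks the ester carbonyl (C2') in a 6-exo-trig Claisen (Dieckmann-type) closure that expels methoxide. The closest known reaction type is the base-mediated Michael–Claisen route from malonates or β-keto esters and enones to cyclohexane-1,3-diones, as in the dimedone preparation, together with the cyclization of δ-keto esters to such diones. The ring closed is the six-membered carbocycle, and no configuration is set because C1' and C3' of 12 each lie between two carbonyl groups and are enolized. Three selectivities are needed: carbon over nitrogen in the conjugate addition, secured because N-addition is reversible and the carbon adduct is the stable one; one addition and not two, secured by slow addition of a near-equimolar amount of 10 to catalytic base in the cold; and Claisen closure on the ester in preference to aldol closure on the pyrrolyl ketone, which would also be six-membered. The last is secured by leaving N–H free: under methoxide the pyrrole is its anion, which makes the ketone a poorly electrophilic vinylogous amidate, the aldol step is reversible, and only the Claisen product leaves the equilibria as a doubly stabilized enolate. The other enolate of the chain ketone (C5') could only form four-membered rings, and the methyl ester is matched to methoxide so no transesterification can occur.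

Step 5
Reactants: 12 4-(4,5-dichloro-1H-pyrrole-2-carbonyl)-2-(4-methylpentyl)cyclohexane-1,3-dione
Product: 13 (4,5-dichloro-1H-pyrrol-2-yl)[2,4-dihydroxy-3-(4-methylpentyl)phenyl]methanone
Conditions: DDQ (1.1 equiv), 1,4-dioxane, rt → 60 °C
Reagents that add atoms: none
Why: Quinone dehydrogenation of a cyclohexane-1,3-dione to a resorcinol: the dienol tautomer of 12 is a cyclohexa-1,3-diene, hydride loss from C6' gives an arenium ion stabilized by both ring oxygens, and loss of the C5' proton gives the arene. The electron-poor dichloropyrrole and the diaryl ketone should be inert to DDQ.

## Compound list

1 | 4,5-dichloro-1H-pyrrole-2-carboxylic acid | OC(=O)c1cc(Cl)c(Cl)[nH]1 | starting material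
2 | potassium methyl malonate (potassium 3-methoxy-3-oxopropanoate) | COC(=O)CC(=O)[O-].[K+] | starting material
3 | (4,5-dichloro-1H-pyrrol-2-yl)(1H-imidazol-1-yl)methanone | O=C(c1cc(Cl)c(Cl)[nH]1)n1ccnc1 | intermediate
4 | 2-(4,5-dichloro-1H-pyrrole-2-carbonyl)-3-methoxy-3-oxopropanoic acid (formed as its magnesium salt) | COC(=O)C(C(=O)O)C(=O)c1cc(Cl)c(Cl)[nH]1 | intermediate
5 | methyl 3-(4,5-dichloro-1H-pyrrol-2-yl)-3-oxopropanoate | COC(=O)CC(=O)c1cc(Cl)c(Cl)[nH]1 | intermediate
6 | 1-bromo-5-methylhexane | CC(C)CCCCBr | starting material
7 | acrolein (prop-2-enal) | C=CC=O | starting material
8 | 5-methylhexylmagnesium bromide | CC(C)CCCC[Mg]Br | intermediate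
9 | 8-methylnon-1-en-3-ol (racemic) | C=CC(O)CCCCC(C)C | intermediate
10 | 8-methylnon-1-en-3-one | C=CC(=O)CCCCC(C)C | intermediate
11 | methyl 2-(4,5-dichloro-1H-pyrrole-2-carbonyl)-10-methyl-5-oxoundecanoate (racemic, enolizable) | COC(=O)C(CCC(=O)CCCCC(C)C)C(=O)c1cc(Cl)c(Cl)[nH]1 | intermediate
12 | 4-(4,5-dichloro-1H-pyrrole-2-carbonyl)-2-(4-methylpentyl)cyclohexane-1,3-dione (both substituted sp3 centres enolizable) | CC(C)CCCC1C(=O)CCC(C(=O)c2cc(Cl)c(Cl)[nH]2)C1=O | intermediate
13 | (4,5-dichloro-1H-pyrrol-2-yl)[2,4-dihydroxy-3-(4-methylpentyl)phenyl]methanone | CC(C)CCCc1c(O)ccc(C(=O)c2cc(Cl)c(Cl)[nH]2)c1O | target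

## Step count and least certain steps

Total step count: 5. Longest linear sequence: 4 steps (steps 2, 3, 4 and 5, from bromide 6 to target 13).

**Step 4 (key step).**
- **What may go wrong.** Adduct 11 may close through the aldol mode onto the pyrrolyl ketone, followed by dehydration. Methoxide may cleave the acylated centre of 11 by a retro-Claisen reaction. A second conjugate addition to 10 may occur. The cause is that the three carbonyl groups of 11 are told apart only by their electronic character.
- **Fallback.** This sets out from enone 10 and acid 1 and returns at target 13; it postpones the aryl–ketone bond.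
  - Dimethyl malonate and 10 with NaOMe in refluxing MeOH should give methyl 3-(4-methylpentyl)-2,4-dioxocyclohexane-1-carboxylate F1. Only ester carbonyls are available here, so only the Claisen mode can close the ring.
  - Aqueous NaOH, then HCl with heating, should hydrolyse and decarboxylate F1 to 2-(4-methylpentyl)cyclohexane-1,3-dione F2.
  - Dehydrogenation over Pd/C in refluxing mesitylene, safe because no chlorine is present at this stage, should give 2-(4-methylpentyl)benzene-1,3-diol F3.
  - Acid 1 with oxalyl chloride and catalytic DMF should give 4,5-dichloro-1H-pyrrole-2-carbonyl chloride F4.
  - Friedel–Crafts acylation of F3 with F4 (AlCl3, 1,2-dichloroethane, 0 °C → rt) should give 13 directly. The two open positions ortho to a hydroxyl group in F3 are equivalent, and any aryl ester formed first would reach the same ketone by Fries rearrangement.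

**Step 5.**
- **What may go wrong.** Over-oxidation after aromatization, by hydride abstraction from the benzylic methylene that lies between the two hydroxyl groups. Alternatively, the strongly acidic enol may couple with the quinone in place of clean loss of hydrogen from C5' and C6'.
- **Fallback.** This sets out from 12 and returns at 13; it replaces hydride abstraction by halogenation and elimination.
  - Iodine in refluxing MeOH should etherify the enol at the C4' carbonyl (the C2' carbonyl is held in the chelated β-diketone), iodinate C1' and eliminate hydrogen iodide. The expected product is (4,5-dichloro-1H-pyrrol-2-yl)[2-hydroxy-4-methoxy-3-(4-methylpentyl)phenyl]methanone F5, in which the oxygen para to the ketone is capped while the ring is oxidized.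
  - BBr3 in CH2Cl2 (−78 → 0 °C) should then cleave the methyl ether to give 13.

**Step 1.**
- **What may go wrong.** Self-acylation of the N–H imidazolide 3 at nitrogen, leading to dimerization, in competition with C-acylation of the magnesium malonate.
- **Fallback.** This sets out from 1 and returns at 5.
  - Meldrum's acid, EDC·HCl and DMAP in CH2Cl2 (0 °C → rt) should give 5-[(4,5-dichloro-1H-pyrrol-2-yl)(hydroxy)methylidene]-2,2-dimethyl-1,3-dioxane-4,6-dione F6. The activated acid is trapped by a fully ionized carbon acid.
  - Reflux of F6 in MeOH should release 5 through the acylketene in a separate, base-free thermal step.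

**Step 3.**
- **What may go wrong.** Slow oxidation of a terminal vinyl carbinol on MnO2, and loss of the vinyl ketone by polymerization or evaporation during concentration.
- **Fallback.** This sets out from Grignard reagent 8 and returns at enone 10, generated in the flask of step 4.
  - 8 and 3-chloropropanoyl chloride with catalytic Fe(acac)3 in THF at −78 °C should give the stable latent enone 1-chloro-8-methylnonan-3-one F7.
  - F7 is charged to step 4 with one extra equivalent of NaOMe, which eliminates hydrogen chloride and releases 10 in the presence of the enolate of 5.

## Further compounds

F1 | step 4 | methyl 3-(4-methylpentyl)-2,4-dioxocyclohexane-1-carboxylate | COC(=O)C1CCC(=O)C(CCCC(C)C)C1=O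
F2 | step 4 | 2-(4-methylpentyl)cyclohexane-1,3-dione | CC(C)CCCC1C(=O)CCCC1=O
F3 | step 4 | 2-(4-methylpentyl)benzene-1,3-diol | CC(C)CCCc1c(O)cccc1O
F4 | step 4 | 4,5-dichloro-1H-pyrrole-2-carbonyl chloride | O=C(Cl)c1cc(Cl)c(Cl)[nH]1
F5 | step 5 | (4,5-dichloro-1H-pyrrol-2-yl)[2-hydroxy-4-methoxy-3-(4-methylpentyl)phenyl]methanone | COc1ccc(C(=O)c2cc(Cl)c(Cl)[nH]2)c(O)c1CCCC(C)C
F6 | step 1 | 5-[(4,5-dichloro-1H-pyrrol-2-yl)(hydroxy)methylidene]-2,2-dimethyl-1,3-dioxane-4,6-dione | CC1(C)OC(=O)C(=C(O)c2cc(Cl)c(Cl)[nH]2)C(=O)O1
F7 | step 3 | 1-chloro-8-methylnonan-3-one | ClCCC(=O)CCCCC(C)C
A1 | alternative 1 | (4-chloro-1H-pyrrol-2-yl)[2,4-dimethoxy-3-(4-methylpentyl)phenyl]methanone | COc1ccc(C(=O)c2cc(Cl)c[nH]2)c(OC)c1CCCC(C)C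
A2 | alternative 1 | 2-amino-1-[2,4-dimethoxy-3-(4-methylpentyl)phenyl]ethan-1-one | COc1ccc(C(=O)CN)c(OC)c1CCCC(C)C
A3 | alternative 1 | 2-chloro-1,3-bis(dimethylamino)trimethinium hexafluorophosphate | CN(C)C=C(Cl)C=[N+](C)C.F[P-](F)(F)(F)(F)F
A4 | alternative 2 | tert-butyl 2,3-dichloro-5-[2,4-dihydroxy-3-(4-methylpentyl)benzoyl]-1H-pyrrole-1-carboxylate | CC(C)CCCc1c(O)ccc(C(=O)c2cc(Cl)c(Cl)n2C(=O)OC(C)(C)C)c1O
A5 | alternative 2 | tert-butyl 2,3-dichloro-5-(prop-2-ynoyl)-1H-pyrrole-1-carboxylate | C#CC(=O)c1cc(Cl)c(Cl)n1C(=O)OC(C)(C)C
A6 | alternative 2 | 1-methoxy-2-(4-methylpentyl)-1,3-bis(trimethylsilyloxy)buta-1,3-diene | COC(O[Si](C)(C)C)=C(CCCC(C)C)C(=C)O[Si](C)(C)C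
A7 | alternative 3 | (4,5-dichloro-1H-pyrrol-2-yl)[2,4-dimethoxy-3-(4-methylpentyl)phenyl]methanone | COc1ccc(C(=O)c2cc(Cl)c(Cl)[nH]2)c(OC)c1CCCC(C)C
A8 | alternative 3 | 2,3-dichloro-6-[2,4-dimethoxy-3-(4-methylpentyl)phenyl]pyridine 1-oxide | COc1ccc(-c2ccc(Cl)c(Cl)[n+]2[O-])c(OC)c1CCCC(C)C
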